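## Retrosynthetic overview

1. The pyranone ring is made last. Its lactone C1–O2 bond (enol lactonisation) and its C3–C4 bond (benzylic anion plus Weinreb amide) are cut to a chlorinated, protected orsellinate and an oxolanyl dienamide.
2. Both double bonds of the (E,E)-diene are cut (Horner–Wadsworth–Emmons, then Wittig) back to the C2 hydroxymethyl group of a 5-methyloxolane-3-ol.
3. The key disconnection is O1–C5 of the oxolane. It gives acyclic (2R,3S)-hex-5-ene-1,2,3-triol, one methylenation away from 2-deoxy-D-ribose, whose C4, C3, C2, C1 and O4 become C2, C3, C4, C5 and O1.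
4. The enabling feature lies in the oxolane ring O1–C2–C3–C4–C5: C4 is a bare CH2 and C5 carries only H and CH3, so O1 on C2 plus a C5=CH2 alkene is a 4-pentenol. The C2 side chain is trans and the C3 hydroxyl cis to the C5 methyl, which is the pattern an aerobic cobalt-catalysed closure favours.
5. Ring order: oxolane (step 2), benzene ring purchased, pyranone ring (step 9).

Key step: step 2

Remark: 2-deoxy-D-ribose is drawn as the open-chain aldehyde through which the commercial lactol reacts. The cobalt catalyst of step 2 is obtained by mixing Co(OAc)2 with two equivalents of commercial 4,4,4-trifluoro-1-phenylbutane-1,3-dione and is not counted as a step.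

## Route

Step 1
Reactants: 1 2-deoxy-D-ribose
Product: 2 (2R,3S)-hex-5-ene-1,2,3-triol
Conditions: Ph3PCH3Br (3.5 equiv), KOtBu (3.3 equiv), THF, 0 °C to rt
Reagents that add atoms: methyltriphenylphosphonium bromide, C[P+](c1ccccc1)(c1ccccc1)c1ccccc1.[Br-]
Why: Wittig methylenation of the open-chain aldehyde in equilibrium with the lactol, with excess ylide buffering the free hydroxyls, should cut the sugar's O4–C1 bond, leave both carbinol stereocentres untouched and release O4 as the free C2 hydroxyl of a 4-pentenol.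

Step 2
Reactants: 2 (2R,3S)-hex-5-ene-1,2,3-triol
Product: 4 (2R,3S,5R)-2-(hydroxymethyl)-5-methyloxolan-3-ol, via oxolan-2-ylmethyl radical 3 (not isolated)
Conditions: bis(4,4,4-trifluoro-1-phenylbutane-1,3-dionato)cobalt (5 mol %), O2 (1 atm), cyclohexa-1,4-diene (15 equiv), PhMe/t-BuOH, 60 °C
Reagents that add atoms: none
Why: The divalent cobalt diketonate takes up O2, binds the C2 hydroxyl of 2 and oxidises the bound alkenol, so that O1 adds to the internal alkene carbon C5 and the terminal carbon is left as the free radical 3, which abstracts a hydrogen atom from cyclohexa-1,4-diene and thereby becomes the C5 methyl group. The closest known reaction type is the Mukaiyama aerobic oxidative cyclisation of 4-pentenols run with reductive termination by a hydrogen-atom donor, a reaction whose parent form is carried out in alcohol solvents, so the two spectator hydroxyls should be tolerated. The oxolane closes in the 5-exo-trig mode. The new stereocentre C5 is controlled by the chair-like, cobalt-bound transition state, in which the C2 hydroxymethyl group lies pseudo-equatorial (methyl trans to it across O1) and the C3 hydroxyl reinforces this (methyl cis to it across C4), so both resident stereocentres of the erythro diol point to the (5R) isomer. The step needs site selectivity among three hydroxyls, secured because only the C2 hydroxyl reaches C5 through a five-membered ring (the primary hydroxyl would need 6-exo and the C3 hydroxyl 4-exo closure), and it needs hydrogen transfer to outrun capture of 3 by O2, secured by the large excess of the diene.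

Step 3
Reactants: 4 (2R,3S,5R)-2-(hydroxymethyl)-5-methyloxolan-3-ol
Product: 6 (E)-3-[(2R,3S,5R)-3-hydroxy-5-methyloxolan-2-yl]prop-2-enal, via oxolane-2-carbaldehyde 5 (not isolated)
Conditions: TEMPO (10 mol %), PhI(OAc)2 (1.1 equiv), CH2Cl2, rt; then Ph3P=CHCHO (1.3 equiv), rt
Reagents that add atoms: (triphenylphosphoranylidene)acetaldehyde, O=CC=P(c1ccccc1)(c1ccccc1)c1ccccc1
Why: The oxoammonium oxidation (TEMPO/PhI(OAc)2) is selective for the primary over the secondary alcohol, and the epimerisable alpha-alkoxy aldehyde is consumed in the same flask by the stabilised ylide in an E-selective Wittig reaction, so that C2 should keep its configuration.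

Step 4
Reactants: 6 (E)-3-[(2R,3S,5R)-3-hydroxy-5-methyloxolan-2-yl]prop-2-enal
Product: 7 (2E,4E)-5-[(2R,3S,5R)-3-hydroxy-5-methyloxolan-2-yl]-N-methoxy-N-methylpenta-2,4-dienamide
Conditions: (EtO)2P(O)CH2C(O)N(OMe)Me, LiCl, DBU, MeCN, 0 °C to rt
Reagents that add atoms: diethyl [2-(methoxy(methyl)amino)-2-oxoethyl]phosphonate, CCOP(=O)(CC(=O)N(C)OC)OCC
Why: Horner–Wadsworth–Emmons olefination under Masamune–Roush conditions (LiCl, amine base) is E-selective with enals and mild enough for the free C3 hydroxyl and the gamma-alkoxy enal.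

Step 5
Reactants: 7 (2E,4E)-5-[(2R,3S,5R)-3-hydroxy-5-methyloxolan-2-yl]-N-methoxy-N-methylpenta-2,4-dienamide
Product: 8 (2E,4E)-5-{(2R,3S,5R)-3-[(tert-butyldimethylsilyl)oxy]-5-methyloxolan-2-yl}-N-methoxy-N-methylpenta-2,4-dienamide
Conditions: TBSCl, imidazole, DMF, rt
Reagents that add atoms: tert-butyldimethylsilyl chloride, CC(C)(C)[Si](C)(C)Cl
Why: Standard silylation of a secondary alcohol, needed so that no alkoxide consumes the benzylic anion in step 8.

Step 6
Reactants: 9 methyl 2,4-dihydroxy-6-methylbenzoate (methyl orsellinate)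
Product: 10 methyl 3-chloro-4,6-dihydroxy-2-methylbenzoate
Conditions: SO2Cl2 (1.05 equiv), CH2Cl2/Et2O, 0 °C
Reagents that add atoms: sulfuryl chloride, O=S(=O)(Cl)Cl
Why: Electrophilic aromatic chlorination of a resorcylate goes to the ring position para to the hydrogen-bonded hydroxyl and ortho to the free hydroxyl (next to the methyl group), and one equivalent of SO2Cl2 at 0 °C should hold it at the monochloride.

Step 7
Reactants: 10 methyl 3-chloro-4,6-dihydroxy-2-methylbenzoate
Product: 11 methyl 3-chloro-4,6-bis(ethoxymethoxy)-2-methylbenzoate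
Conditions: NaH (2.5 equiv), EtOCH2Cl (2.5 equiv), DMF, 0 °C to rt
Reagents that add atoms: chloromethyl ethyl ether, CCOCCl
Why: Williamson-type O-alkylation of both phenoxides gives base-stable acetal ethers that tolerate the lithium amide of step 8 and leave under mild acid.

Step 8
Reactants: 11 methyl 3-chloro-4,6-bis(ethoxymethoxy)-2-methylbenzoate; 8 silyl-protected oxolanyl dienyl Weinreb amide
Product: 13 methyl 2-[(3E,5E)-6-{(2R,3S,5R)-3-[(tert-butyldimethylsilyl)oxy]-5-methyloxolan-2-yl}-2-oxohexa-3,5-dien-1-yl]-3-chloro-4,6-bis(ethoxymethoxy)benzoate, via lithiated toluate 12 (not isolated)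
Conditions: 11 (1.3 equiv), LiN(iPr)2 (2.6 equiv), THF, −78 °C, 10 min; then 8, −78 °C, 15 min; AcOH quench
Reagents that add atoms: none
Why: Lateral lithiation of the ortho-toluate followed by acylation with a Weinreb amide, whose chelated tetrahedral adduct stops over-addition, is established for chlorinated bis(alkoxymethoxy) toluates and alpha,beta-unsaturated Weinreb amides; low temperature and short contact favour 1,2- over conjugate addition, and the second equivalent of base covers the acidic product.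

Step 9
Reactants: 13 benzylic dienyl keto ester
Product: 14 5-chloro-6,8-bis(ethoxymethoxy)-3-[(1E,3E)-4-{(2R,3S,5R)-3-[(tert-butyldimethylsilyl)oxy]-5-methyloxolan-2-yl}buta-1,3-dien-1-yl]-1H-isochromen-1-one
Conditions: DBU (1.5 equiv), PhMe, 60 °C
Reagents that add atoms: none
Why: Base-mediated enol lactonisation, in which the conjugated enolate oxygen attacks the neighbouring methyl ester (6-exo-trig acyl substitution) and loss of methoxide gives the pyranone ring, is a closure that 2-(2-oxoalkyl)benzoates undergo readily.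

Step 10
Reactants: 14 protected isocoumarin
Product: 15 5-chloro-6,8-dihydroxy-3-{(1E,3E)-4-[(2R,3S,5R)-3-hydroxy-5-methyloxolan-2-yl]buta-1,3-dien-1-yl}-1H-isochromen-1-one
Conditions: 48% aq. HF, MeCN, 0 °C to rt
Reagents that add atoms: none
Why: Aqueous HF in MeCN hydrolyses the two phenolic ethoxymethyl acetals and cleaves the silyl ether in one global deprotection, at an acidity that should be too low to ionise the dienylic C2–O1 bond.

## Compound list

1 | 2-deoxy-D-ribose (open-chain form) | O=CC[C@H](O)[C@H](O)CO | starting material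
2 | (2R,3S)-hex-5-ene-1,2,3-triol | C=CC[C@H](O)[C@H](O)CO | intermediate
3 | [(2R,4S,5R)-4-hydroxy-5-(hydroxymethyl)oxolan-2-yl]methyl radical (not isolated) | [CH2][C@@H]1C[C@H](O)[C@@H](CO)O1 | intermediate
4 | (2R,3S,5R)-2-(hydroxymethyl)-5-methyloxolan-3-ol | C[C@@H]1C[C@H](O)[C@@H](CO)O1 | intermediate
5 | (2S,3S,5R)-3-hydroxy-5-methyloxolane-2-carbaldehyde (not isolated) | C[C@@H]1C[C@H](O)[C@@H](C=O)O1 | intermediate
6 | (E)-3-[(2R,3S,5R)-3-hydroxy-5-methyloxolan-2-yl]prop-2-enal | C[C@@H]1C[C@H](O)[C@@H](/C=C/C=O)O1 | intermediate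
7 | (2E,4E)-5-[(2R,3S,5R)-3-hydroxy-5-methyloxolan-2-yl]-N-methoxy-N-methylpenta-2,4-dienamide | C[C@@H]1C[C@H](O)[C@@H](/C=C/C=C/C(=O)N(C)OC)O1 | intermediate
8 | (2E,4E)-5-{(2R,3S,5R)-3-[(tert-butyldimethylsilyl)oxy]-5-methyloxolan-2-yl}-N-methoxy-N-methylpenta-2,4-dienamide | C[C@@H]1C[C@H](O[Si](C)(C)C(C)(C)C)[C@@H](/C=C/C=C/C(=O)N(C)OC)O1 | intermediate
9 | methyl 2,4-dihydroxy-6-methylbenzoate | COC(=O)c1c(C)cc(O)cc1O | starting material
10 | methyl 3-chloro-4,6-dihydroxy-2-methylbenzoate | COC(=O)c1c(C)c(Cl)c(O)cc1O | intermediate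
11 | methyl 3-chloro-4,6-bis(ethoxymethoxy)-2-methylbenzoate | COC(=O)c1c(C)c(Cl)c(OCOCC)cc1OCOCC | intermediate
12 | methyl 3-chloro-4,6-bis(ethoxymethoxy)-2-(lithiomethyl)benzoate (not isolated) | COC(=O)c1c(C[Li])c(Cl)c(OCOCC)cc1OCOCC | intermediate
13 | methyl 2-[(3E,5E)-6-{(2R,3S,5R)-3-[(tert-butyldimethylsilyl)oxy]-5-methyloxolan-2-yl}-2-oxohexa-3,5-dien-1-yl]-3-chloro-4,6-bis(ethoxymethoxy)benzoate | C[C@@H]1C[C@H](O[Si](C)(C)C(C)(C)C)[C@@H](/C=C/C=C/C(=O)Cc2c(Cl)c(OCOCC)cc(OCOCC)c2C(=O)OC)O1 | intermediate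
14 | 5-chloro-6,8-bis(ethoxymethoxy)-3-[(1E,3E)-4-{(2R,3S,5R)-3-[(tert-butyldimethylsilyl)oxy]-5-methyloxolan-2-yl}buta-1,3-dien-1-yl]-1H-isochromen-1-one | C[C@@H]1C[C@H](O[Si](C)(C)C(C)(C)C)[C@@H](/C=C/C=C/c2cc3c(Cl)c(OCOCC)cc(OCOCC)c3c(=O)o2)O1 | intermediate
15 | 5-chloro-6,8-dihydroxy-3-{(1E,3E)-4-[(2R,3S,5R)-3-hydroxy-5-methyloxolan-2-yl]buta-1,3-dien-1-yl}-1H-isochromen-1-one | C[C@@H]1C[C@H](O)[C@@H](/C=C/C=C/c2cc3c(Cl)c(O)cc(O)c3c(=O)o2)O1 | target

## Step count and risks

Total step count: 10.
Longest linear sequence: 8 steps (1, 2, 3, 4, 5, 8, 9, 10).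

**Step 2.**
- What may go wrong: the triol may chelate the catalyst and stall turnover. Dioxygen may capture the carbon radical before hydrogen transfer. Facial selectivity at C5 may be insufficient.
- Fallback: an ionic, two-stage closure of the same bond. Setting out from 2, iodoetherification (I2, NaHCO3, MeCN, 0 °C; 5-exo opening of the iodonium ion by the C2 hydroxyl) should give (2R,3S,5S)-2-(hydroxymethyl)-5-(iodomethyl)oxolan-3-ol F1.
- Any C5 epimer can be removed at this stage by chromatography or crystallisation. Radical deiodination (Bu3SnH, AIBN, PhMe, 80 °C) comes back to the route at 4.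

**Step 8.**
- What may go wrong: the benzylic anion may add in a conjugate (1,4 or 1,6) sense to the dienamide. Excess amide base may cause vinylogous deprotonation at C2 of the oxolane.
- Fallback: the ketone is made by olefination instead of acylation with a diene. Setting out from 11 and 6, the lithiated toluate 12 is acylated with 2-chloro-N-methoxy-N-methylacetamide, which has no conjugate acceptor. This should give methyl 3-chloro-2-(3-chloro-2-oxopropyl)-4,6-bis(ethoxymethoxy)benzoate F2.
- PPh3 (PhMe, 60 °C) converts it to the acylmethyl triphenylphosphonium chloride F3, and aqueous Na2CO3 gives the stabilised keto ylide F4.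
- In parallel, 6 is silylated (TBSCl, imidazole, DMF) to (E)-3-{(2R,3S,5R)-3-[(tert-butyldimethylsilyl)oxy]-5-methyloxolan-2-yl}prop-2-enal F5.
- An E-selective Wittig reaction of the two (PhMe, 60 °C) comes back to the route at 13.

**Step 10.**
- What may go wrong: acid may ionise the dienylic C2–O1 bond during acetal hydrolysis, with epimerisation at C2 or ring opening.
- Fallback: an acid-free protecting-group scheme. Setting out from 10, both phenols are allylated (allyl bromide, K2CO3, DMF) to methyl 3-chloro-2-methyl-4,6-bis(prop-2-enyloxy)benzoate F6.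
- LiN(iPr)2 (THF, −78 °C) gives the lithiated bis(allyl) toluate F7, which is acylated with 8 to the bis(allyl) keto ester F8. DBU (PhMe, 60 °C) closes the bis(allyl) isocoumarin F9.
- Pd(PPh3)4 with morpholine (THF, rt) removes both aryl allyl ethers under neutral conditions. Zerovalent palladium ionises only the aryl allyl ethers. The product is the C3 silyl ether of the target F10.
- Bu4NF buffered with AcOH (THF, 0 °C) comes back to the route at 15.

## Further compounds

F1 | step 2 | (2R,3S,5S)-2-(hydroxymethyl)-5-(iodomethyl)oxolan-3-ol | IC[C@@H]1C[C@H](O)[C@@H](CO)O1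
F2 | step 8 | methyl 3-chloro-2-(3-chloro-2-oxopropyl)-4,6-bis(ethoxymethoxy)benzoate | COC(=O)c1c(CC(=O)CCl)c(Cl)c(OCOCC)cc1OCOCC
F3 | step 8 | {3-[2-chloro-3,5-bis(ethoxymethoxy)-6-(methoxycarbonyl)phenyl]-2-oxopropyl}triphenylphosphonium chloride | COC(=O)c1c(CC(=O)C[P+](c2ccccc2)(c2ccccc2)c2ccccc2)c(Cl)c(OCOCC)cc1OCOCC.[Cl-]
F4 | step 8 | methyl 3-chloro-4,6-bis(ethoxymethoxy)-2-[2-oxo-3-(triphenylphosphoranylidene)propyl]benzoate | COC(=O)c1c(CC(=O)C=P(c2ccccc2)(c2ccccc2)c2ccccc2)c(Cl)c(OCOCC)cc1OCOCC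
F5 | step 8 | (E)-3-{(2R,3S,5R)-3-[(tert-butyldimethylsilyl)oxy]-5-methyloxolan-2-yl}prop-2-enal | C[C@@H]1C[C@H](O[Si](C)(C)C(C)(C)C)[C@@H](/C=C/C=O)O1
F6 | step 10 | methyl 3-chloro-2-methyl-4,6-bis(prop-2-enyloxy)benzoate | COC(=O)c1c(C)c(Cl)c(OCC=C)cc1OCC=C
F7 | step 10 | methyl 3-chloro-2-(lithiomethyl)-4,6-bis(prop-2-enyloxy)benzoate | COC(=O)c1c(C[Li])c(Cl)c(OCC=C)cc1OCC=C
F8 | step 10 | methyl 2-[(3E,5E)-6-{(2R,3S,5R)-3-[(tert-butyldimethylsilyl)oxy]-5-methyloxolan-2-yl}-2-oxohexa-3,5-dien-1-yl]-3-chloro-4,6-bis(prop-2-enyloxy)benzoate | C[C@@H]1C[C@H](O[Si](C)(C)C(C)(C)C)[C@@H](/C=C/C=C/C(=O)Cc2c(Cl)c(OCC=C)cc(OCC=C)c2C(=O)OC)O1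
F9 | step 10 | 5-chloro-6,8-bis(prop-2-enyloxy)-3-[(1E,3E)-4-{(2R,3S,5R)-3-[(tert-butyldimethylsilyl)oxy]-5-methyloxolan-2-yl}buta-1,3-dien-1-yl]-1H-isochromen-1-one | C[C@@H]1C[C@H](O[Si](C)(C)C(C)(C)C)[C@@H](/C=C/C=C/c2cc3c(Cl)c(OCC=C)cc(OCC=C)c3c(=O)o2)O1
F10 | step 10 | 5-chloro-6,8-dihydroxy-3-[(1E,3E)-4-{(2R,3S,5R)-3-[(tert-butyldimethylsilyl)oxy]-5-methyloxolan-2-yl}buta-1,3-dien-1-yl]-1H-isochromen-1-one | C[C@@H]1C[C@H](O[Si](C)(C)C(C)(C)C)[C@@H](/C=C/C=C/c2cc3c(Cl)c(O)cc(O)c3c(=O)o2)O1
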